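**Retrosynthetic overview**
1. The exocyclic (E)-alkene is cut last: Horner–Wadsworth–Emmons union of lactone phosphonate 13 (fragment 2) with C17 aldehyde 8 (fragment 1).
2. Fragment 1 comes from (5E,9E)-farnesylacetone, which already holds both (E)-trisubstituted alkenes: the terminal isopropylidene becomes the aldehyde (epoxide, then periodic acid), and the methyl ketone becomes the butenolide.
3. Fragment 2 comes from chiral-pool (S)-5-(hydroxymethyl)butyrolactone: oxidation, isopropylidene Wittig, α-phosphonylation.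
4. Ring order: the γ-lactone (ring A) is bought intact with its stereocentre; the butenolide (ring B) is closed in step 3; the two fragments are joined in step 8.

Assumption: (5E,9E)-farnesylacetone is bought as the single E,E isomer; the oxirane centre made in step 1 is racemic on purpose (it is excised in step 4), and C3 of 12 and 13 is an irrelevant epimer mixture.

**Step 1**
Reactants: 1 (5E,9E)-farnesylacetone [(5E,9E)-6,10,14-trimethylpentadeca-5,9,13-trien-2-one]
Product: 3 racemic epoxy ketone (5E,9E)-12-(3,3-dimethyloxiran-2-yl)-6,10-dimethyldodeca-5,9-dien-2-one, via terminal bromohydrin 2 (not isolated)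
Conditions: NBS (1.1 equiv), THF/H2O, 0 °C; then K2CO3, MeOH, rt
Reagents that add atoms: water, O (epoxide oxygen); N-bromosuccinimide, O=C1CCC(=O)N1Br (bromine of intermediate 2 only, lost on ring closure)
Why: Bromohydrin formation followed by intramolecular Williamson closure (van Tamelen terminal epoxidation) is selective for the terminal isopropylidene of a coiled polyprenyl chain in aqueous THF, leaves the ketone alone, and gives the oxirane centre as a racemate that is removed later.

**Step 2**
Reactants: 3 racemic epoxy ketone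
Product: 5 (5E,9E)-1-bromo-12-(3,3-dimethyloxiran-2-yl)-6,10-dimethyldodeca-5,9-dien-2-one, via trimethylsilyl enol ether 4 (not isolated)
Conditions: LiN(i-Pr)2, Me3SiCl, THF, −78 °C; then NBS, −78 → 0 °C
Reagents that add atoms: N-bromosuccinimide, O=C1CCC(=O)N1Br; chlorotrimethylsilane, C[Si](C)(C)Cl (silyl group of intermediate 4 only)
Why: Kinetic enolisation at the methyl group with in-situ silylation, then electrophilic α-bromination of the silyl enol ether, which reacts with NBS far faster than the trisubstituted alkenes; the epoxide tolerates the cold, basic, anhydrous medium and no stereocentre is formed.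

**Step 3**
Reactants: 5 bromomethyl ketone
Product: 7 4-[(3E,7E)-10-(3,3-dimethyloxiran-2-yl)-4,8-dimethyldeca-3,7-dien-1-yl]furan-2(5H)-one, via phosphonoacetate ester 6 (not isolated)
Conditions: (EtO)2P(O)CH2CO2H, K2CO3 (3 equiv), 18-crown-6 (cat.), MeCN, rt then 50 °C
Reagents that add atoms: diethylphosphonoacetic acid, OC(=O)CP(=O)(OCC)OCC
Why: Carboxylate SN2 displacement of the primary α-bromo ketone followed by intramolecular Horner–Wadsworth–Emmons olefination onto the ketone closes the butenolide, whose ring fixes the alkene geometry; no stereocentre is formed.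

**Step 4**
Reactants: 7 epoxy butenolide
Product: 8 (4E,8E)-4,8-dimethyl-11-(5-oxo-2,5-dihydrofuran-3-yl)undeca-4,8-dienal
Conditions: H5IO6, THF/Et2O, 0 °C
Reagents that add atoms: none
Why: Periodic acid opens the trisubstituted epoxide to the glycol and cleaves it (Malaprade-type oxidative cleavage) to the aldehyde and acetone without touching the alkenes or the butenolide, which also deletes the racemic oxirane centre.

**Step 5**
Reactants: 9 (S)-5-(hydroxymethyl)dihydrofuran-2(3H)-one
Product: 10 (S)-5-oxotetrahydrofuran-2-carbaldehyde (used crude at once)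
Conditions: (COCl)2, DMSO, CH2Cl2, −78 °C; i-Pr2NEt, −78 → −30 °C; non-aqueous work-up
Reagents that add atoms: none
Why: Swern oxidation stops at the aldehyde under cold, anhydrous conditions, and the hindered amine keeps the chiral-pool (S) centre from epimerising.

**Step 6**
Reactants: 10 (S)-5-oxotetrahydrofuran-2-carbaldehyde
Product: 11 (S)-5-(2-methylprop-1-en-1-yl)dihydrofuran-2(3H)-one
Conditions: i-PrPPh3I, n-BuLi, THF, 0 °C; then 10, −78 → 0 °C
Reagents that add atoms: isopropyltriphenylphosphonium iodide, CC(C)[P+](c1ccccc1)(c1ccccc1)c1ccccc1.[I-]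
Why: Wittig olefination with the non-stabilised isopropylidene ylide attacks the aldehyde at −78 °C faster than the lactone carbonyl or the α-proton, so the (S) centre is carried through unchanged and the new alkene has no geometry to control.

**Step 7**
Reactants: 11 (S)-5-(2-methylprop-1-en-1-yl)dihydrofuran-2(3H)-one
Product: 13 diethyl [(5S)-5-(2-methylprop-1-en-1-yl)-2-oxotetrahydrofuran-3-yl]phosphonate (C3 epimers), via lactone phosphonite 12 (not isolated)
Conditions: LiN(i-Pr)2, THF/Et2O, −78 °C; ClP(OEt)2, −78 °C → rt; then air, rt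
Reagents that add atoms: diethyl chlorophosphite, CCOP(Cl)OCC; dioxygen (air), O=O
Why: C-phosphinylation of the lactone enolate with the trivalent phosphorus chloride, then air oxidation to the phosphonate; C5 is not acidic so the (S) centre is safe, and the new C3 centre is erased in step 8.

**Step 8**
Reactants: 13 lactone phosphonate; 8 C17 butenolide aldehyde
Product: 14 (3E,5S)-3-[(4E,8E)-4,8-dimethyl-11-(5-oxo-2,5-dihydrofuran-3-yl)undeca-4,8-dien-1-ylidene]-5-(2-methylprop-1-en-1-yl)dihydrofuran-2(3H)-one (CNP0237694.1)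
Conditions: NaH (0.95 equiv relative to 13), THF, 0 °C; then 8, 0 °C → rt
Reagents that add atoms: none
Why: Horner–Wadsworth–Emmons olefination of the preformed sodium phosphonate is expected to favour the (E)-alkylidene lactone with the chain anti to the lactone carbonyl, and the weakly basic anion leaves the butenolide, the enolisable aldehyde and the C5 (S) centre alone.

**Compound list**
1 | (5E,9E)-farnesylacetone, (5E,9E)-6,10,14-trimethylpentadeca-5,9,13-trien-2-one | CC(C)=CCC/C(C)=C/CC/C(C)=C/CCC(C)=O | starting material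
2 | (5E,9E)-13-bromo-14-hydroxy-6,10,14-trimethylpentadeca-5,9-dien-2-one (racemic) | CC(C)(O)C(Br)CC/C(C)=C/CC/C(C)=C/CCC(C)=O | intermediate
3 | (5E,9E)-12-(3,3-dimethyloxiran-2-yl)-6,10-dimethyldodeca-5,9-dien-2-one (racemic) | CC1(C)OC1CC/C(C)=C/CC/C(C)=C/CCC(C)=O | intermediate
4 | {[(5E,9E)-12-(3,3-dimethyloxiran-2-yl)-6,10-dimethyldodeca-1,5,9-trien-2-yl]oxy}trimethylsilane | CC1(C)OC1CC/C(C)=C/CC/C(C)=C/CCC(=C)O[Si](C)(C)C | intermediate
5 | (5E,9E)-1-bromo-12-(3,3-dimethyloxiran-2-yl)-6,10-dimethyldodeca-5,9-dien-2-one | CC1(C)OC1CC/C(C)=C/CC/C(C)=C/CCC(=O)CBr | intermediate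
6 | (5E,9E)-12-(3,3-dimethyloxiran-2-yl)-6,10-dimethyl-2-oxododeca-5,9-dien-1-yl 2-(diethoxyphosphoryl)acetate | CC1(C)OC1CC/C(C)=C/CC/C(C)=C/CCC(=O)COC(=O)CP(=O)(OCC)OCC | intermediate
7 | 4-[(3E,7E)-10-(3,3-dimethyloxiran-2-yl)-4,8-dimethyldeca-3,7-dien-1-yl]furan-2(5H)-one | CC1(C)OC1CC/C(C)=C/CC/C(C)=C/CCC2=CC(=O)OC2 | intermediate
8 | (4E,8E)-4,8-dimethyl-11-(5-oxo-2,5-dihydrofuran-3-yl)undeca-4,8-dienal | O=CCC/C(C)=C/CC/C(C)=C/CCC1=CC(=O)OC1 | intermediate
9 | (S)-5-(hydroxymethyl)dihydrofuran-2(3H)-one | OC[C@@H]1CCC(=O)O1 | starting material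
10 | (S)-5-oxotetrahydrofuran-2-carbaldehyde | O=C[C@@H]1CCC(=O)O1 | intermediate
11 | (S)-5-(2-methylprop-1-en-1-yl)dihydrofuran-2(3H)-one | CC(C)=C[C@@H]1CCC(=O)O1 | intermediate
12 | diethyl [(5S)-5-(2-methylprop-1-en-1-yl)-2-oxotetrahydrofuran-3-yl]phosphonite (C3 epimers) | CC(C)=C[C@@H]1CC(P(OCC)OCC)C(=O)O1 | intermediate
13 | diethyl [(5S)-5-(2-methylprop-1-en-1-yl)-2-oxotetrahydrofuran-3-yl]phosphonate (C3 epimers) | CC(C)=C[C@@H]1CC(P(=O)(OCC)OCC)C(=O)O1 | intermediate
14 | (3E,5S)-3-[(4E,8E)-4,8-dimethyl-11-(5-oxo-2,5-dihydrofuran-3-yl)undeca-4,8-dien-1-ylidene]-5-(2-methylprop-1-en-1-yl)dihydrofuran-2(3H)-one | CC(C)=C[C@@H]1C/C(=C\CC/C(C)=C/CC/C(C)=C/CCC2=CC(=O)OC2)C(=O)O1 | target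

**Totals**
Total step count: 8. Longest linear sequence: 5 steps (steps 1, 2, 3, 4 and 8); the lactone branch is steps 5, 6, 7 and 8.

**Steps most likely to fail, each with a fallback**

Step 2 (methyl-selective bromination beside an epoxide and two alkenes; a C3-bromo isomer or alkene bromination would spoil the butenolide closure). The fallback sets out from 3 and comes back at 7, so it also replaces step 3. Claisen-type C-acylation of 3 with NaH and dimethyl carbonate in refluxing THF goes at the methyl group and gives the β-keto ester methyl (6E,10E)-13-(3,3-dimethyloxiran-2-yl)-7,11-dimethyl-3-oxotrideca-6,10-dienoate F1. Triflation of its chelated sodium enolate (NaH, PhNTf2, THF, 0 °C) gives the (Z)-enol triflate methyl (2Z,6E,10E)-13-(3,3-dimethyloxiran-2-yl)-7,11-dimethyl-3-{[(trifluoromethyl)sulfonyl]oxy}trideca-2,6,10-trienoate F2. Stille coupling with Bu3SnCH2OH (Pd(PPh3)4, LiCl, dioxane, 90 °C) gives with retention the hydroxy ester methyl (2Z,6E,10E)-13-(3,3-dimethyloxiran-2-yl)-3-(hydroxymethyl)-7,11-dimethyltrideca-2,6,10-trienoate F3, which lactonises in the flask to 7.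

Step 6 (a basic, hindered ylide on a labile α-acyloxy aldehyde; risk of epimerisation, lactone attack or low yield). The fallback sets out from 10 and comes back at 11. Non-basic methylenation of 10 with Zn, CH2Br2 and TiCl4 in THF/CH2Cl2 gives (S)-5-vinyldihydrofuran-2(3H)-one F4. Cross-metathesis of F4 in neat 2-methyl-2-butene with (H2IMes)(PCy3)Cl2Ru=CHPh (second-generation Grubbs catalyst) at 40 °C converts the vinyl group into the 2-methylprop-1-enyl group and gives 11.

Step 8 (E/Z ratio of the phosphonate olefination, and base sensitivity of aldehyde 8). The fallback sets out from 11 and comes back at 14, replacing steps 7 and 8 with a stabilised-ylide Wittig reaction. Enolate bromination of 11 (LiN(SiMe3)2, THF, −78 °C; CBr4) gives (5S)-3-bromo-5-(2-methylprop-1-en-1-yl)dihydrofuran-2(3H)-one F5. Heating with PPh3 in toluene at 90 °C gives [(5S)-5-(2-methylprop-1-en-1-yl)-2-oxotetrahydrofuran-3-yl]triphenylphosphonium bromide F6. Aqueous NaOH/CH2Cl2 gives the ylide (5S)-5-(2-methylprop-1-en-1-yl)-3-(triphenylphosphoranylidene)dihydrofuran-2(3H)-one F7. Heating F7 with 8 in toluene at 80 °C should give the (E)-alkylidene lactone 14 under the thermodynamic control typical of stabilised ylides.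

**Further compounds**
F1 | step 2 | methyl (6E,10E)-13-(3,3-dimethyloxiran-2-yl)-7,11-dimethyl-3-oxotrideca-6,10-dienoate | CC1(C)OC1CC/C(C)=C/CC/C(C)=C/CCC(=O)CC(=O)OC
F2 | step 2 | methyl (2Z,6E,10E)-13-(3,3-dimethyloxiran-2-yl)-7,11-dimethyl-3-{[(trifluoromethyl)sulfonyl]oxy}trideca-2,6,10-trienoate | CC1(C)OC1CC/C(C)=C/CC/C(C)=C/CC/C(OS(=O)(=O)C(F)(F)F)=C/C(=O)OC
F3 | step 2 | methyl (2Z,6E,10E)-13-(3,3-dimethyloxiran-2-yl)-3-(hydroxymethyl)-7,11-dimethyltrideca-2,6,10-trienoate | CC1(C)OC1CC/C(C)=C/CC/C(C)=C/CC/C(CO)=C/C(=O)OC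
F4 | step 6 | (S)-5-vinyldihydrofuran-2(3H)-one | C=C[C@@H]1CCC(=O)O1
F5 | step 8 | (5S)-3-bromo-5-(2-methylprop-1-en-1-yl)dihydrofuran-2(3H)-one (C3 epimers) | CC(C)=C[C@@H]1CC(Br)C(=O)O1
F6 | step 8 | [(5S)-5-(2-methylprop-1-en-1-yl)-2-oxotetrahydrofuran-3-yl]triphenylphosphonium bromide | CC(C)=C[C@@H]1CC([P+](c2ccccc2)(c2ccccc2)c2ccccc2)C(=O)O1.[Br-]
F7 | step 8 | (5S)-5-(2-methylprop-1-en-1-yl)-3-(triphenylphosphoranylidene)dihydrofuran-2(3H)-one | CC(C)=C[C@@H]1CC(=P(c2ccccc2)(c2ccccc2)c2ccccc2)C(=O)O1
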